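Readings and results were generated by integration with made-up constants, and the scatter is random.

The flask is charged with less protic impurity than free monomer, and the quench takes one of each, so protic impurity is the limiting reagent of that side step. I therefore watched its charge first.

| flask | free monomer | protic impurity | initiator | remark | time |
|---|---|---|---|---|---|
| gamma | 1 mM (fed, over 1.0 min) | 1 mM | 9.8 µM | run made earlier; the fed solution adds 0.20 times the starting volume |  |
| delta | 1.5 mM (fed, over 1.0 min) | 1 mM | 9.8 µM | run made earlier; the fed solution adds 0.20 times the starting volume |  |
| theta | 2 mM (fed, over 1.0 min) | 1.5 mM | 9.8 µM | run made earlier; the fed solution adds 0.20 times the starting volume |  |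
| flask | 2.0 mM (fed, over 1.0 min) | 1.00 mM | 9.8 µM | the fed solution adds 0.20 times the starting volume | 3.0 min |

| run | time / min | monomer in chains / % | free monomer / % |
|---|---|---|---|
| gamma | 0.250 | 1.5 | 18.4 |
| gamma | 0.417 | 4.8 | 24.4 |
| gamma | 0.667 | 8.3 | 32.0 |
| gamma | 1.00 | 13.9 | 42.5 |
| gamma | 1.50 | 19.5 | 21.8 |
| gamma | 2.50 | 22.2 | 8.8 |
| gamma | 4.00 | 23.5 | 2.6 |
| delta | 0.500 | 5.8 | 27.1 |
| delta | 1.00 | 14.6 | 46.7 |
| delta | 1.50 | 20.7 | 28.6 |
| delta | 2.00 | 23.1 | 20.0 |
| delta | 2.50 | 24.9 | 16.7 |
| delta | 3.00 | 26.4 | 14.9 |
| delta | 4.00 | 25.8 | 10.8 |
| theta | 0.333 | 3.1 | 18.2 |
| theta | 0.833 | 8.8 | 33.5 |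
| theta | 1.50 | 17.1 | 22.3 |
| theta | 2.50 | 20.6 | 11.8 |
| theta | 4.00 | 22.7 | 7.2 |

(standard deviation of a reading: 0.5 percentage points)

- charges are per starting volume, the dose included; the dosed solution carries all of it
- the average divides the monomer in chains by the number of chains, living and dead together; two radicals that join make one chain
- reactions considered so far: initiator -> 2 initiating radical; free monomer + initiating radical -> growing radical + monomer in chains; free monomer + growing radical -> monomer in chains + growing radical; 2 growing radical -> dead chain; protic impurity + free monomer -> quenched substrate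
- the earlier runs do not show the number of chains; that part of a forecast is a guess
- percentages count the whole charge, also what has not yet gone in

- average number of monomer units in a chain (living and dead chains, two that joined counted as one) at 3.0 min
- part of the free monomer that has reacted at 3.0 min

I called the impurity's charge over the monomer's charge the quench share: the fraction of the monomer charge the impurity can take. I assumed the impurity was spent by the asked time and borrowed the monomer in chains from the delta run, which had the same initiator, at 3.00 min.

quench share = 50.0%
monomer in chains = 26.4%
reacted = 76.4%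

The runs show no chain count, so I guessed one chain per initiator charged.

dp = 53.9

The weak link was the borrowed chain fraction. The delta run kept 14.9% free at that time, less than the 23.6% my reckoning left in this flask. So I scaled the delta run's late gain of 5.7 percentage points, counted from 1.50 min, by that ratio of free monomer. This used the end ratio over the whole stretch, so I took it as an upper figure.

monomer in chains = 29.7%
reacted = 79.7%
dp = 60.7

I committed to the span between the two reckonings. The forecast gave 76% (71% to 81%) and dp 45 (28 to 80), and said of the second: “The chain count is a guess”.

The flask gave 77.3% reacted and dp 59.1.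

    initiator → 2 initiating radical (k = 0.0220 s⁻¹)
    free monomer + initiating radical → growing radical + monomer in chains (k = 2.50 × 10⁷ L mol⁻¹ s⁻¹)
    free monomer + growing radical → monomer in chains + growing radical, rate k3*[growing radical]*[free monomer] (k = 4.00 × 10⁵ L mol⁻¹ s⁻¹)
    2 growing radical → dead chain (k = 2.00 × 10⁸ L mol⁻¹ s⁻¹)
    protic impurity + free monomer → quenched substrate (k = 42.0 L mol⁻¹ s⁻¹)

At 3.00 min the flask held 48.9% as quenched substrate against the quench share of 50.0%, with 2.21% of the impurity charge left. It held 28.4% as monomer in chains, more than the delta reading I had borrowed.

For the neighbour flask with 3.4 mM of free monomer, the quench share was 29.4%. That neighbour flask computed to 29.4% quenched substrate, with 63.7% reacted and dp 121.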